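**Assumption:** bicyclic compounds carry clerodane numbering (ring A = C1–C5 + C10, ring B = C5–C10, C17 on C8, C18 on C4, C19 on C5, C20 on C9, side chain C11–C16); β is the face of H-10, α the face of the C5 methyl; 1,3-dicarbonyl compounds are drawn as keto forms and their freely epimerising centres are left undefined.

## Retrosynthetic overview

1. Target ⇐ furan-to-butenolide oxidation, C4 ketone methylenation and acylations; the 7β,8β-diol comes from dihydroxylation of a 7-ene that carries a 6α-acetate.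
2. The 8-methyl-7-en-6-one ⇐ Stork–Danheiser methyl transposition of a ring B 6,8-dione; the C9 quaternary centre and the C11 carbinol ⇐ aldol of the dione polyanion with (furan-3-yl)acetaldehyde.
3. Bicyclic 4,6,8-trione ⇐ key step: one-pot intramolecular Michael/Claisen double cyclisation of an acyclic methyl-diketone enoate. Ring A closes first (C5–C10), ring B second (C7–C8).
4. Acyclic precursor ⇐ dianion of 3-methylpentane-2,4-dione + (R)-benzyl glycidyl ether (C1, the only purchased stereocentre), then oxidation/Wittig.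

## Route

Step 1
Reactants: 1 3-methylpentane-2,4-dione; 2 (R)-benzyl glycidyl ether
Product: 3 (7R)-8-(benzyloxy)-7-hydroxy-3-methyloctane-2,4-dione
Conditions: NaH (1.0 equiv), THF, 0 °C; n-BuLi (1.05 equiv), −20 °C; 2, −20 → 25 °C; 1 M HCl to pH 5
Reagents that add atoms: none
Why: Hauser dianion alkylation: the terminal carbanion of the diketone dianion opens the epoxide at its unhindered CH2 (SN2), so the stereocentre of 2 is carried over unchanged as C1.

Step 2
Reactants: 3 (7R)-8-(benzyloxy)-7-hydroxy-3-methyloctane-2,4-dione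
Product: 4 (7R)-8-(benzyloxy)-7-[(tert-butyldimethylsilyl)oxy]-3-methyloctane-2,4-dione
Conditions: TBSCl, imidazole, DMF, 25 °C
Reagents that add atoms: tert-butyldimethylsilyl chloride CC(C)(C)[Si](C)(C)Cl
Why: Standard silylation of the secondary alcohol, which also stops it closing onto the γ-ketone; no stereocentre is touched.

Step 3
Reactants: 4 (7R)-8-(benzyloxy)-7-[(tert-butyldimethylsilyl)oxy]-3-methyloctane-2,4-dione
Product: 5 (7R)-7-[(tert-butyldimethylsilyl)oxy]-8-hydroxy-3-methyloctane-2,4-dione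
Conditions: H2 (1 atm), Pd/C, EtOAc, 25 °C
Reagents that add atoms: none
Why: Hydrogenolysis of the benzyl ether over Pd/C leaves the silyl ether and the diketone untouched.

Step 4
Reactants: 5 (7R)-7-[(tert-butyldimethylsilyl)oxy]-8-hydroxy-3-methyloctane-2,4-dione
Product: 7 ethyl (2E,4R)-4-[(tert-butyldimethylsilyl)oxy]-2,8-dimethyl-7,9-dioxodec-2-enoate, via aldehyde 6 (not isolated)
Conditions: (n-Pr)4N[RuO4] (5 mol%), NMO (1.5 equiv), 4 Å MS, CH2Cl2, 25 °C; then Ph3P=C(CH3)CO2Et (1.5 equiv), 25 → 40 °C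
Reagents that add atoms: ethyl 2-(triphenylphosphoranylidene)propanoate CCOC(=O)C(C)=P(c1ccccc1)(c1ccccc1)c1ccccc1
Why: Ley–Griffith oxidation followed in the same flask by a Wittig reaction of the stabilised ylide, which gives the (E)-2-methyl enoate and avoids isolating the epimerisable α-silyloxy aldehyde.

Step 5 (key step)
Reactants: 7 ethyl (2E,4R)-4-[(tert-butyldimethylsilyl)oxy]-2,8-dimethyl-7,9-dioxodec-2-enoate
Product: 9 1β-[(tert-butyldimethylsilyl)oxy]-5α,9β-dimethyl-trans-decalin-4,6,8-trione, via Michael adduct 8 (not isolated)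
Conditions: t-BuOK (0.2 equiv), THF, 0 → 25 °C; then t-BuOK (2.3 equiv), 25 → 45 °C; 1 M HCl
Reagents that add atoms: none
Why: Tandem intramolecular Michael addition–Dieckmann-type Claisen condensation: the chelated potassium diketonate adds 6-exo to the (E)-enoate through a chair in which the C1 silyloxy group is equatorial (allylic 1,3-strain puts H-1 in the enoate plane, so C5 attacks C10 anti to the OSi group) and the exocyclic acetyl is held cis to the ring-carbonyl oxygen and therefore ends equatorial with the C5 methyl axial, which fixes C10 and the quaternary C5 with the trans relationship needed, after which the acetyl enolate acylates itself with the ester to close ring B and the 6,8-dione is removed from all equilibria as its enolate.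

Step 6
Reactants: 10 furan-3-carbaldehyde
Product: 12 (furan-3-yl)acetaldehyde, via enol ether 11 (not isolated)
Conditions: Ph3P(Cl)CH2OCH3, t-BuOK, THF, 0 °C; then 1 M HCl, THF, 25 °C
Reagents that add atoms: (methoxymethyl)triphenylphosphonium chloride COC[P+](c1ccccc1)(c1ccccc1)c1ccccc1.[Cl-]; water O
Why: Wittig methoxymethylenation followed by acid hydrolysis of the enol ether, a one-carbon homologation; the sensitive aldehyde is used at once.

Step 7
Reactants: 9 1β-[(tert-butyldimethylsilyl)oxy]-5α,9β-dimethyl-trans-decalin-4,6,8-trione; 12 (furan-3-yl)acetaldehyde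
Product: 13 (11S)-1β-[(tert-butyldimethylsilyl)oxy]-9β-[2-(furan-3-yl)-1-hydroxyethyl]-5α,9α-dimethyl-trans-decalin-4,6,8-trione
Conditions: LiN(i-Pr)2 (3.3 equiv), THF, −78 → −20 °C; CeCl3 (1.5 equiv), −78 °C; 12, −78 °C; AcOH
Reagents that add atoms: none
Why: Hauser-type polyanion aldol: with C4 parked as its enolate, the terminal C9 carbanion of the 6,8-dione dianion (the most reactive site) is transmetalated to cerium and adds to the aldehyde from the β face, anti to the axial C5 methyl, which creates the C9 quaternary centre (C20 α, C11 β), and a closed Zimmerman–Traxler chair in which C20 is the enolate substituent cis to oxygen gives the 11S carbinol (hydroxyl syn to C20).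

Step 8
Reactants: 13 (11S)-1β-[(tert-butyldimethylsilyl)oxy]-9β-[2-(furan-3-yl)-1-hydroxyethyl]-5α,9α-dimethyl-trans-decalin-4,6,8-trione
Product: 14 (11S)-1β-[(tert-butyldimethylsilyl)oxy]-9β-[2-(furan-3-yl)-1-hydroxyethyl]-6-methoxy-5α,9α-dimethyl-trans-decal-6-ene-4,8-dione
Conditions: (CH3O)2SO2, K2CO3, acetone, 25 °C
Reagents that add atoms: dimethyl sulfate COS(=O)(=O)OC
Why: O-Alkylation of the cyclic 1,3-dione (vinylogous ester formation): the dione enolate is methylated on O6, the oxygen that is neither crowded by the fully substituted C9 side chain nor hydrogen-bonded to the C11 hydroxyl, so that C8 remains the carbonyl group; no stereocentre is involved.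

Step 9
Reactants: 14 (11S)-1β-[(tert-butyldimethylsilyl)oxy]-9β-[2-(furan-3-yl)-1-hydroxyethyl]-6-methoxy-5α,9α-dimethyl-trans-decal-6-ene-4,8-dione
Product: 17 (11S)-9β-[2-(furan-3-yl)-1-hydroxyethyl]-1β-hydroxy-5α,8,9α-trimethyl-trans-decal-7-ene-4,6-dione, via carbinol 15 (not isolated), via silyl enone 16 (not isolated)
Conditions: LiN(i-Pr)2 (2.2 equiv), THF, −78 °C; CH3Li (4 equiv), −78 → 0 °C; then 48% aq HF–MeCN (1:9), 0 → 25 °C
Reagents that add atoms: methyllithium [Li]C
Why: Stork–Danheiser alkylative enone transposition: after the C11 hydroxyl and the C4 ketone have been masked in situ as alkoxide and enolate, methyllithium adds 1,2 to the C8 vinylogous-ester carbonyl, and aqueous HF then ionises the tertiary allylic carbinol, hydrolyses the enol ether to the 8-methyl-7-en-6-one and cleaves the C1 silyl ether; the new C8 centre is lost again, so no stereocontrol is needed.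

Step 10
Reactants: 17 (11S)-9β-[2-(furan-3-yl)-1-hydroxyethyl]-1β-hydroxy-5α,8,9α-trimethyl-trans-decal-7-ene-4,6-dione
Product: 18 (11S)-9β-[2-(furan-3-yl)-1-hydroxyethyl]-1β,6α-dihydroxy-5α,8,9α-trimethyl-trans-decal-7-en-4-one
Conditions: NaBH4, CeCl3·7H2O, MeOH, −78 → −40 °C
Reagents that add atoms: none
Why: Luche 1,2-reduction: hydride attacks the enone carbonyl axially from the β face, away from the axial C5 methyl on the neighbouring carbon, to give the equatorial 6α-alcohol, while the more hindered non-conjugated C4 ketone is reduced much more slowly under these conditions.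

Step 11
Reactants: 18 (11S)-9β-[2-(furan-3-yl)-1-hydroxyethyl]-1β,6α-dihydroxy-5α,8,9α-trimethyl-trans-decal-7-en-4-one
Product: 19 (11S)-1β,6α,11-triacetoxy-9β-[2-(furan-3-yl)ethyl]-5α,8,9α-trimethyl-trans-decal-7-en-4-one (acetoxy on C1 of the ethyl group = C11)
Conditions: Ac2O, pyridine, DMAP, 25 → 40 °C
Reagents that add atoms: acetic anhydride CC(=O)OC(C)=O
Why: Acetylation (DMAP catalysis) of the three secondary hydroxyls; the ketone and the furan are inert and no stereocentre changes.

Step 12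
Reactants: 19 the 1β,6α,11-triacetate of the 7-en-4-one
Product: 20 (11S)-1β,6α,11-triacetoxy-9β-[2-(furan-3-yl)ethyl]-7β,8β-dihydroxy-5α,8α,9α-trimethyl-trans-decalin-4-one
Conditions: OsO4 (0.2 equiv), NMO (3 equiv), acetone–H2O (8:1), 40 °C
Reagents that add atoms: 4-methylmorpholine N-oxide C[N+]1([O-])CCOCC1; water O
Why: Upjohn syn-dihydroxylation: OsO4 adds to the trisubstituted alkene on the β face, anti to the allylic 6α-acetoxy group (Kishi rule) and away from the axial methyls on C5 and C9 that cover the α face, which sets 7β-OH and 8β-OH (8α-methyl) in one step; ketone, esters and the furan are tolerated.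

Step 13
Reactants: 20 the 7β,8β-diol triacetate
Product: 21 (11S)-1β,6α,11-triacetoxy-9β-[2-(furan-3-yl)ethyl]-8β-hydroxy-7β-(isobutyryloxy)-5α,8α,9α-trimethyl-trans-decalin-4-one
Conditions: (CH3)2CHCOCl, pyridine, DMAP, CH2Cl2, 0 → 25 °C
Reagents that add atoms: isobutyryl chloride CC(C)C(=O)Cl
Why: Acylation: only the secondary C7 hydroxyl reacts, the tertiary C8 hydroxyl being too hindered, so the isobutyrate is placed regioselectively with no change at any stereocentre.

Step 14
Reactants: 21 the 7β-isobutyrate 4-ketone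
Product: 22 (11S)-1β,6α,11-triacetoxy-15,16-epoxy-8β-hydroxy-7β-(isobutyryloxy)cleroda-4(18),13(16),14-triene (the furan analogue of the target)
Conditions: Zn, CH2Br2, TiCl4, THF–CH2Cl2, 0 → 25 °C
Reagents that add atoms: dibromomethane BrCBr
Why: Takai–Lombardo methylenation: the non-basic gem-dizinc/titanium reagent converts the hindered C4 ketone into the exocyclic methylene without enolisation and without attacking the four esters, the tertiary alcohol or the furan.

Step 15
Reactants: 22 the furan analogue of the target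
Product: 25 (1R,5R,6R,7S,8R,9S,10S,11S)-1,6,11-triacetoxy-8-hydroxy-7-(isobutyryloxy)cleroda-4(18),13-dien-15,16-olide, via endoperoxide 23 (not isolated), via hydroxybutenolide 24 (not isolated)
Conditions: O2, tetraphenylporphyrin (cat.), hν, i-Pr2NEt, CH2Cl2, −78 °C; then NaBH4, EtOH, 0 °C
Reagents that add atoms: dioxygen O=O
Why: Furan photooxygenation: [4+2] addition of singlet oxygen gives the endoperoxide, from which the hindered amine removes the bridgehead proton remote from the substituent (Kornblum–DeLaMare-type fragmentation) to give the 4-substituted 5-hydroxybutenolide, and NaBH4 reduces its open-chain aldehyde form so that the hydroxy acid relactonises to the 15,16-olide; the 1,1-disubstituted alkene reacts far more slowly with singlet oxygen and the esters survive brief borohydride treatment.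

## Compound list

1 | 3-methylpentane-2,4-dione | CC(=O)C(C)C(C)=O | starting material
2 | (R)-benzyl glycidyl ether, (2R)-2-[(benzyloxy)methyl]oxirane | C(OCc1ccccc1)[C@H]1CO1 | starting material
3 | (7R)-8-(benzyloxy)-7-hydroxy-3-methyloctane-2,4-dione | CC(=O)C(C)C(=O)CC[C@@H](O)COCc1ccccc1 | intermediate
4 | (7R)-8-(benzyloxy)-7-[(tert-butyldimethylsilyl)oxy]-3-methyloctane-2,4-dione | CC(=O)C(C)C(=O)CC[C@@H](O[Si](C)(C)C(C)(C)C)COCc1ccccc1 | intermediate
5 | (7R)-7-[(tert-butyldimethylsilyl)oxy]-8-hydroxy-3-methyloctane-2,4-dione | CC(=O)C(C)C(=O)CC[C@@H](O[Si](C)(C)C(C)(C)C)CO | intermediate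
6 | (2R)-2-[(tert-butyldimethylsilyl)oxy]-6-methyl-5,7-dioxooctanal | CC(=O)C(C)C(=O)CC[C@@H](O[Si](C)(C)C(C)(C)C)C=O | intermediate (not isolated)
7 | ethyl (2E,4R)-4-[(tert-butyldimethylsilyl)oxy]-2,8-dimethyl-7,9-dioxodec-2-enoate | CC(=O)C(C)C(=O)CC[C@@H](O[Si](C)(C)C(C)(C)C)/C=C(\C)C(=O)OCC | intermediate
8 | ethyl 2-{2-acetyl-6-[(tert-butyldimethylsilyl)oxy]-2-methyl-3-oxocyclohexyl}propanoate (ring A; 1β-OSi, 5α-methyl, 5β-acetyl, 10β-H) | O=C1CC[C@@H](O[Si](C)(C)C(C)(C)C)[C@H](C(C)C(=O)OCC)[C@@]1(C)C(C)=O | intermediate (not isolated)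
9 | 1β-[(tert-butyldimethylsilyl)oxy]-5α,9β-dimethyl-trans-decalin-4,6,8-trione (10β-H; C9 epimerisable) | O=C1CC[C@@H](O[Si](C)(C)C(C)(C)C)[C@H]2[C@@]1(C)C(=O)CC(=O)[C@@H]2C | intermediate
10 | furan-3-carbaldehyde | O=Cc1ccoc1 | starting material
11 | 3-(2-methoxyethenyl)furan (E/Z mixture) | COC=Cc1ccoc1 | intermediate (not isolated)
12 | (furan-3-yl)acetaldehyde | O=CCc1ccoc1 | intermediate
13 | (11S)-1β-[(tert-butyldimethylsilyl)oxy]-9β-[2-(furan-3-yl)-1-hydroxyethyl]-5α,9α-dimethyl-trans-decalin-4,6,8-trione | O=C1CC[C@@H](O[Si](C)(C)C(C)(C)C)[C@H]2[C@@]1(C)C(=O)CC(=O)[C@]2(C)[C@H](Cc3ccoc3)O | intermediate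
14 | 6-methoxy-6-ene-4,8-dione (6-O-methyl vinylogous ester of 13) | O=C1CC[C@@H](O[Si](C)(C)C(C)(C)C)[C@H]2[C@@]1(C)C(OC)=CC(=O)[C@]2(C)[C@H](Cc3ccoc3)O | intermediate
15 | 8-hydroxy-6-methoxy-8-methyl-6-en-4-one (methyllithium adduct of 14, C8 epimers) | O=C1CC[C@@H](O[Si](C)(C)C(C)(C)C)[C@H]2[C@@]1(C)C(OC)=CC(C)(O)[C@]2(C)[C@H](Cc3ccoc3)O | intermediate (not isolated)
16 | 1β-silyloxy-8-methyl-7-ene-4,6-dione (1-O-silyl ether of 17) | O=C1CC[C@@H](O[Si](C)(C)C(C)(C)C)[C@H]2[C@@]1(C)C(=O)C=C(C)[C@]2(C)[C@H](Cc3ccoc3)O | intermediate (not isolated)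
17 | (11S)-9β-[2-(furan-3-yl)-1-hydroxyethyl]-1β-hydroxy-5α,8,9α-trimethyl-trans-decal-7-ene-4,6-dione | O=C1CC[C@@H](O)[C@H]2[C@@]1(C)C(=O)C=C(C)[C@]2(C)[C@H](Cc3ccoc3)O | intermediate
18 | (11S)-9β-[2-(furan-3-yl)-1-hydroxyethyl]-1β,6α-dihydroxy-5α,8,9α-trimethyl-trans-decal-7-en-4-one | O=C1CC[C@@H](O)[C@H]2[C@@]1(C)[C@@H](O)C=C(C)[C@]2(C)[C@H](Cc3ccoc3)O | intermediate
19 | 1β,6α,11-triacetate of 18 | O=C1CC[C@@H](OC(C)=O)[C@H]2[C@@]1(C)[C@@H](OC(C)=O)C=C(C)[C@]2(C)[C@H](Cc3ccoc3)OC(C)=O | intermediate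
20 | 1β,6α,11-triacetoxy-7β,8β-dihydroxy-8α-methyl 4-ketone (furan side chain) | O=C1CC[C@@H](OC(C)=O)[C@H]2[C@@]1(C)[C@@H](OC(C)=O)[C@H](O)[C@](C)(O)[C@]2(C)[C@H](Cc3ccoc3)OC(C)=O | intermediate
21 | 1β,6α,11-triacetoxy-8β-hydroxy-7β-(isobutyryloxy) 4-ketone (furan side chain) | O=C1CC[C@@H](OC(C)=O)[C@H]2[C@@]1(C)[C@@H](OC(C)=O)[C@H](OC(=O)C(C)C)[C@](C)(O)[C@]2(C)[C@H](Cc3ccoc3)OC(C)=O | intermediate
22 | (11S)-1β,6α,11-triacetoxy-15,16-epoxy-8β-hydroxy-7β-(isobutyryloxy)cleroda-4(18),13(16),14-triene | C=C1CC[C@@H](OC(C)=O)[C@H]2[C@@]1(C)[C@@H](OC(C)=O)[C@H](OC(=O)C(C)C)[C@](C)(O)[C@]2(C)[C@H](Cc3ccoc3)OC(C)=O | intermediate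
23 | furan 2,5-endoperoxide of 22 (2,3,7-trioxabicyclo[2.2.1]hept-5-en-5-yl at C12; bridgehead epimers) | C=C1CC[C@@H](OC(C)=O)[C@H]2[C@@]1(C)[C@@H](OC(C)=O)[C@H](OC(=O)C(C)C)[C@](C)(O)[C@]2(C)[C@H](CC3=CC4OOC3O4)OC(C)=O | intermediate (not isolated)
24 | 16-hydroxy-15,16-olide (4-substituted 5-hydroxyfuran-2(5H)-one, C16 epimers) | C=C1CC[C@@H](OC(C)=O)[C@H]2[C@@]1(C)[C@@H](OC(C)=O)[C@H](OC(=O)C(C)C)[C@](C)(O)[C@]2(C)[C@H](CC3=CC(=O)OC3O)OC(C)=O | intermediate (not isolated)
25 | (1R,5R,6R,7S,8R,9S,10S,11S)-1,6,11-triacetoxy-8-hydroxy-7-(isobutyryloxy)cleroda-4(18),13-dien-15,16-olide (1β,6α-OAc, 7β-ester, 8β-OH) | C=C1CC[C@@H](OC(C)=O)[C@H]2[C@@]1(C)[C@@H](OC(C)=O)[C@H](OC(=O)C(C)C)[C@](C)(O)[C@]2(C)[C@H](CC1=CC(=O)OC1)OC(C)=O | target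

## Step count and risks

Total step count: 15. Longest linear sequence: 14 (steps 1–5 and 7–15; step 6 is a one-step side branch).

**Step 5 (double cyclisation).** The Michael adduct is a non-enolisable 2,2-disubstituted 1,3-diketone that alkoxide can cleave (retro-Claisen), and the ring fusion relies on the chelated-diketonate chair. The fallback sets out from 5 and comes back at 9. Alcohol 5 is oxidised as in step 4 but the aldehyde is trapped with Ph3P=C(CH3)CHO to give the enal (2E,4R)-4-[(tert-butyldimethylsilyl)oxy]-2,8-dimethyl-7,9-dioxodec-2-enal F1. Its diketone adds to the more electrophilic enal with catalytic K2CO3 to give the ring A keto aldehyde 2-{2-acetyl-6-[(tert-butyldimethylsilyl)oxy]-2-methyl-3-oxocyclohexyl}propanal F2. An intramolecular aldol of the acetyl group onto the aldehyde closes ring B as the hydroxy dione 1β-[(tert-butyldimethylsilyl)oxy]-8-hydroxy-5α,9β-dimethyl-trans-decalin-4,6-dione F3. This closure releases no alkoxide and is reversible, so the trans-fused isomer can be reached by equilibration. Oxidation with (n-Pr)4N[RuO4]/NMO then gives 9.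

**Step 7 (aldol at C9).** A tertiary carbanion has to be formed next to two other anionic sites, the aldehyde is enolisable, and the C11 configuration depends on a closed transition state. The fallback sets out from 9 and comes back at 13. Trione 9 is persilylated (LiN(i-Pr)2, then Me3SiCl) to the tris(trimethylsilyl) enol ether 1β-[(tert-butyldimethylsilyl)oxy]-5α,9-dimethyl-4,6,8-tris(trimethylsilyloxy)decalin-3,6,8-triene F4. A BF3·OEt2-mediated Mukaiyama aldol with 12 at the terminal C9 of the 6,8-bis(silyloxy)diene is non-basic, so no proton is taken from the aldehyde, and aqueous acid work-up gives 13. The C11 ratio from this open transition state would have to be checked.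

**Step 9 (methyl addition and transposition).** The C4 ketone is protected only as its enolate, the C8 carbonyl is hindered, and the lithium aldolate at C11 can undergo retro-aldol cleavage on warming. The fallback sets out from 14 and comes back at 17. The C4 ketone is protected covalently (Me3SiOCH2CH2OSiMe3, cat. Me3SiOTf, CH2Cl2, −78 °C; the vinylogous ester is inert) as the C4 ethylene ketal of 14 F5. Methyllithium is then added without amide base, and aqueous HCl followed by HF–MeCN unmasks the enone, the ketone and the C1 hydroxyl to give 17.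

## Further compounds

F1 | step 5 | (2E,4R)-4-[(tert-butyldimethylsilyl)oxy]-2,8-dimethyl-7,9-dioxodec-2-enal | CC(=O)C(C)C(=O)CC[C@@H](O[Si](C)(C)C(C)(C)C)/C=C(\C)C=O
F2 | step 5 | 2-{2-acetyl-6-[(tert-butyldimethylsilyl)oxy]-2-methyl-3-oxocyclohexyl}propanal | O=C1CC[C@@H](O[Si](C)(C)C(C)(C)C)[C@H](C(C)C=O)[C@@]1(C)C(C)=O
F3 | step 5 | 1β-[(tert-butyldimethylsilyl)oxy]-8-hydroxy-5α,9β-dimethyl-trans-decalin-4,6-dione | O=C1CC[C@@H](O[Si](C)(C)C(C)(C)C)[C@H]2[C@@]1(C)C(=O)CC(O)[C@@H]2C
F4 | step 7 | 1β-[(tert-butyldimethylsilyl)oxy]-5α,9-dimethyl-4,6,8-tris(trimethylsilyloxy)decalin-3,6,8-triene | C[Si](C)(C)OC1=CC[C@@H](O[Si](C)(C)C(C)(C)C)[C@H]2[C@@]1(C)C(O[Si](C)(C)C)=CC(O[Si](C)(C)C)=C2C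
F5 | step 9 | C4 ethylene ketal of 14 | O1CCOC12CC[C@@H](O[Si](C)(C)C(C)(C)C)[C@H]3[C@@]2(C)C(OC)=CC(=O)[C@]3(C)[C@H](Cc4ccoc4)O
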